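All runs are calculated with constants of no real substance.

A ratio of 0.305 is what Wednesday's run gives for the resting ratio, defined as summed target readings over summed isomer readings once neither amount moves. The question is whether that number carries over to a new flask with a different charge.

| flask | substrate | reagent | remark | time |
|---|---|---|---|---|
| Wednesday's | 7.0 × 10⁻⁴ M | 0.65 mM | run made earlier |  |
| Thursday's | 0.0011 M | 0.65 mM | run made earlier |  |
| flask | 5.0 × 10⁻⁴ M | 0.650 mM |  | 20 h |

| run | time / h | target / % | isomer of the product / % |
|---|---|---|---|
| Wednesday's | 2.00 | 5.4 | 16.6 |
| Wednesday's | 4.00 | 5.2 | 17.1 |
| Wednesday's | 10.0 | 5.2 | 16.9 |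
| Wednesday's | 25.0 | 5.0 | 17.7 |
| Thursday's | 3.00 | 1.1 | 3.2 |
| Thursday's | 8.00 | 1.1 | 2.7 |
| Thursday's | 15.0 | 0.4 | 2.7 |
| Thursday's | 25.0 | 0.6 | 2.9 |

(standard deviation of a reading: 0.3 percentage points)

- ratio of target to isomer of the product at 30 s
- ratio of target to isomer of the product at 25 min
- ratio of target to isomer of the product at 20 h
- which of target and isomer of the product there is more of at 20 h

- percentages count the substrate that a species holds: one side product A counts as two
- what was read earlier has a scatter of 0.3 percentage points, one standard deviation
- steps that have been proposed: substrate + reagent -> intermediate + released group; intermediate <-> target; intermediate <-> isomer of the product; substrate + target -> side product A; 2 reagent -> homo dimer; substrate + released group -> side product B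

The proposed steps allow two extremes, each solvable in the head.

Kinetic control: target and isomer of the product never return to the intermediate, while substrate + target → side product A drains target. This extreme demands a lower ratio on Thursday's run, whose substrate charge is larger.

Thermodynamic control: both exchange through the intermediate, so the ratio is an equilibrium property, independent of the charge.

The same reckoning on Thursday's run gives:

Thursday's resting ratio = summed target / summed isomer = 0.278

This is the looser number, since its target readings lie between 0.4% and 1.1% with a scatter of 0.3 percentage points. Target plus isomer at the first reading falls from 22.0% on Wednesday's run to 4.30% on Thursday's, yet the resting ratio goes only from 0.305 to 0.278. The runs therefore stand near the second extreme, and this reckoning commits the flask at 20 h to 0.305, with isomer of the product ahead. It gives no figure for 30 s or 25 min, which lie before any reading.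

The forecast gives 1 at 30 s, 0.36 at 25 min and 0.3 at 20 h, with isomer of the product ahead: “Equilibrium doesn't depend on concentration”.

The flask gives 2.85, 0.299 and 0.300 at those times, with isomer of the product ahead.

    substrate + reagent → intermediate + released group (k = 34.5 M⁻¹ s⁻¹)
    intermediate ⇌ target (K = 0.870, k = 0.0415 s⁻¹)
    intermediate ⇌ isomer of the product (K = 2.90, k = 0.00842 s⁻¹)
    substrate + target → side product A (k = 18.3 M⁻¹ s⁻¹)
    2 reagent → homo dimer (k = 37.0 M⁻¹ s⁻¹)
    substrate + released group → side product B (k = 71.1 M⁻¹ s⁻¹)

The forecast parts from the flask at 30 s: the rate constant from intermediate to target is 4.93 times that to isomer of the product. In the flask, target and isomer stand level at 0.0313 h, much earlier than 20 h. Applying 0.305 to the flask's 23.0% of isomer gives 7.02% of target, and the flask holds 6.91%. With 0.0026 M of reagent, the neighbouring flask holds 35.1% of isomer at 20 h, so 0.305 gives 10.7% of target, and that flask stands at 10.5%.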